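**Retrosynthetic overview**
1. The furan is cut across C4–C5 and O–C6: its O–C3=C4(CO2Me) half is the enol of a β-keto ester and C5–C6–C7 is a propargyl unit. One intramolecular C-propargylation/5-exo-dig oxa-cyclisation of an acyclic chain therefore closes the 14-membered carbocycle (the 13-membered 2,5-furanophane ring) and the furan together.
2. The acyclic chain is cut at C9–C10 (Weinreb amide plus a β-oxido alkyllithium from an (R)-2-methylglycidol-derived C5–C9 alkyne, the source of C8) and at C3–C4 (Roskamp homologation of a C3 aldehyde).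
3. C10–C12 with both stereocentres come from dimethyl (2R,3R)-epoxysuccinate, opened with inversion at C12 by a copper-catalysed Grignard reagent that carries C13–C3.
4. C1 and its isopropenyl group come from (S)-carvone by oxidative excision of the enone carbon that bears the methyl group.
5. Ring order: no ring before the key step; carbocycle and furan form in the same operation; desilylation ends the route.

Key step: step 19

Remark: atoms are numbered as in a cembrane (C1 CH–isopropenyl, C2 CH2, C3–C6 furan carbons with CO2Me on C4 and H on C5, C7 CH2, C8 C(OH)CH3, C9 CH2, C10 C=O, C11 CHOH, C12 CH–CO2Me, C13/C14 CH2), the target being (1R,8R,11R,12S); the C8 descriptor reads S while C7 is an sp or sp2 carbon (CIP priority change only); compounds 1, 7 and 14 are assumed to be commercial.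

Step 1
Reactants: 1 (S)-(+)-carvone
Product: 2 (1S,4S,6S)-1-methyl-4-(prop-1-en-2-yl)-7-oxabicyclo[4.1.0]heptan-2-one
Conditions: 30% H2O2, NaOH (cat.), MeOH, 0 °C
Reagents that add atoms: hydrogen peroxide, OO
Why: Weitz–Scheffer nucleophilic epoxidation reacts only at the electron-poor enone (the isopropenyl group is inert) and hydroperoxide should add anti to the ring substituent to give the trans-epoxide, whose two new centres are excised in step 2.

Step 2
Reactants: 2 (1S,4S,6S)-1-methyl-4-(prop-1-en-2-yl)-7-oxabicyclo[4.1.0]heptan-2-one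
Product: 3 (3S)-5-oxo-3-(prop-1-en-2-yl)pentanoic acid
Conditions: H5IO6 (3 equiv), THF/H2O, 23 → 40 °C
Reagents that add atoms: periodic acid, OI(O)(O)(O)(O)=O; water, O
Why: acid-assisted hydrolysis of the epoxide and Malaprade-type periodate cleavage of the glycol and of the 1,2-dicarbonyl unit excise the methyl-bearing carbon as acetic acid and leave a differentiated acid/aldehyde pair, while the stereocentre and the 1,1-disubstituted alkene are not involved.

Step 3
Reactants: 3 (3S)-5-oxo-3-(prop-1-en-2-yl)pentanoic acid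
Product: 4 methyl (3S)-5,5-dimethoxy-3-(prop-1-en-2-yl)pentanoate
Conditions: HC(OMe)3, MeOH, TsOH (cat.), 23 °C
Reagents that add atoms: methanol, CO; trimethyl orthoformate, COC(OC)OC
Why: Fischer esterification and dimethyl acetal formation run together with the orthoester as water scavenger, and the mild acid should leave the isopropenyl group and the non-epimerisable stereocentre unchanged.

Step 4
Reactants: 4 methyl (3S)-5,5-dimethoxy-3-(prop-1-en-2-yl)pentanoate
Product: 5 (3R)-5,5-dimethoxy-3-(prop-1-en-2-yl)pentan-1-ol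
Conditions: LiAlH4, THF, 0 °C
Reagents that add atoms: none
Why: hydride reduction of the ester to the primary alcohol, with acetal and alkene inert (the descriptor changes by priority only).

Step 5
Reactants: 5 (3R)-5,5-dimethoxy-3-(prop-1-en-2-yl)pentan-1-ol
Product: 6 (3S)-5-iodo-1,1-dimethoxy-3-(prop-1-en-2-yl)pentane
Conditions: I2, PPh3, imidazole, CH2Cl2, 0 → 23 °C
Reagents that add atoms: iodine, II
Why: Appel-type iodination (SN2 at the primary carbinol) under imidazole-buffered conditions that keep the acetal.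

Step 6
Reactants: 7 (R)-2-methylglycidol, [(2R)-2-methyloxiran-2-yl]methanol
Product: 8 (2S)-2-methyloxirane-2-carbaldehyde
Conditions: SO3·pyridine, DMSO, iPr2NEt, CH2Cl2, 0 °C (solution used directly)
Reagents that add atoms: none
Why: Parikh–Doering oxidation under basic conditions spares the epoxide, and the quaternary stereocentre cannot epimerise.

Step 7
Reactants: 8 (2S)-2-methyloxirane-2-carbaldehyde
Product: 9 (2R)-2-ethynyl-2-methyloxirane
Conditions: MeC(O)C(N2)P(O)(OMe)2, K2CO3, MeOH, 0 → 23 °C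
Reagents that add atoms: dimethyl (1-diazo-2-oxopropyl)phosphonate, CC(=O)C(=[N+]=[N-])P(=O)(OC)OC
Why: Ohira–Bestmann (Seyferth–Gilbert) homologation of a non-enolisable aldehyde gives the terminal alkyne without touching the stereocentre.

Step 8
Reactants: 9 (2R)-2-ethynyl-2-methyloxirane
Product: 11 3-[(2R)-2-methyloxiran-2-yl]prop-2-yn-1-ol, via lithium acetylide 10 (not isolated)
Conditions: n-BuLi, THF, −78 °C; (CH2O)n, −78 → 0 °C; aq. NH4Cl
Reagents that add atoms: formaldehyde (as paraformaldehyde), C=O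
Why: acetylide addition to formaldehyde installs C5 with its oxygen, and a lithium acetylide does not open an epoxide without a Lewis acid.

Step 9
Reactants: 11 3-[(2R)-2-methyloxiran-2-yl]prop-2-yn-1-ol
Product: 12 (2R)-2-{3-[(4-methoxyphenyl)methoxy]prop-1-yn-1-yl}-2-methyloxirane
Conditions: NaH, 4-MeOC6H4CH2Cl, Bu4NI (cat.), THF/DMF, 0 → 23 °C
Reagents that add atoms: 4-methoxybenzyl chloride, COc1ccc(CCl)cc1
Why: Williamson etherification of the primary propargylic alkoxide, which cannot reach the epoxide intramolecularly.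

Step 10
Reactants: 12 (2R)-2-{3-[(4-methoxyphenyl)methoxy]prop-1-yn-1-yl}-2-methyloxirane
Product: 13 (2R)-1-iodo-5-[(4-methoxyphenyl)methoxy]-2-methylpent-3-yn-2-ol
Conditions: LiI, AcOH, THF, 0 → 23 °C
Reagents that add atoms: lithium iodide, [Li+].[I-]
Why: SN2 opening of the 2,2-disubstituted epoxide by iodide at the unhindered CH2 (the alkynyl group disfavours ionisation at the quaternary carbon) leaves the C–O bond of the stereocentre intact.

Step 11
Reactants: 6 (3S)-5-iodo-1,1-dimethoxy-3-(prop-1-en-2-yl)pentane; 14 dimethyl (2R,3R)-oxirane-2,3-dicarboxylate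
Product: 16 dimethyl (2R,3S)-2-hydroxy-3-[(3R)-5,5-dimethoxy-3-(prop-1-en-2-yl)pentyl]butanedioate, via Grignard reagent 15 (not isolated)
Conditions: 6, Mg, THF, 23 °C; then 14 (1.5 equiv), CuI (10 mol %), THF, −40 → −20 °C; aq. NH4Cl
Reagents that add atoms: none
Why: copper-catalysed Grignard opening of a 2,3-epoxy ester (organocuprate SN2) occurs at the carbon α to the ester with inversion, and because 14 is C2-symmetric both carbons are equivalent, so C11 keeps R and C12 should become S.

Step 12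
Reactants: 16 dimethyl (2R,3S)-2-hydroxy-3-[(3R)-5,5-dimethoxy-3-(prop-1-en-2-yl)pentyl]butanedioate
Product: 17 methyl (2S,3R)-2-[(3R)-5,5-dimethoxy-3-(prop-1-en-2-yl)pentyl]-3-hydroxy-4-[methoxy(methyl)amino]-4-oxobutanoate
Conditions: MeNH(OMe)·HCl, AlMe3, CH2Cl2, 0 → 23 °C
Reagents that add atoms: N,O-dimethylhydroxylamine hydrochloride, CNOC.Cl
Why: Weinreb amidation with the aluminium amide should be directed by the aluminium alkoxide of the free C11 hydroxyl to the adjacent, more electrophilic α-hydroxy ester (C10), the α-branched C20 ester reacting more slowly, and no stereocentre is touched.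

Step 13
Reactants: 17 methyl (2S,3R)-2-[(3R)-5,5-dimethoxy-3-(prop-1-en-2-yl)pentyl]-3-hydroxy-4-[methoxy(methyl)amino]-4-oxobutanoate; 13 (2R)-1-iodo-5-[(4-methoxyphenyl)methoxy]-2-methylpent-3-yn-2-ol
Product: 20 methyl (2S,3R,6S)-2-[(3R)-5,5-dimethoxy-3-(prop-1-en-2-yl)pentyl]-3,6-dihydroxy-9-[(4-methoxyphenyl)methoxy]-6-methyl-4-oxonon-7-ynoate, via lithium alkoxide 18 (not isolated), via dilithio reagent 19 (not isolated)
Conditions: 17, LiN(SiMe3)2 (1.0 equiv), THF, −78 °C; 13, n-BuLi (1.0 equiv) then t-BuLi (2.0 equiv), Et2O, −78 °C; mix, −78 → −50 °C; aq. NH4Cl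
Reagents that add atoms: none
Why: Weinreb ketone synthesis in which iodine–lithium exchange on the lithium alkoxide of 13 gives a β-oxido alkyllithium (oxide is a poor leaving group at −78 °C) that should add once to the chelated amide to form the C9–C10 bond, with C8 carried in unchanged from 13 and C11/C12 kept by the low temperature.

Step 14
Reactants: 20 methyl (2S,3R,6S)-2-[(3R)-5,5-dimethoxy-3-(prop-1-en-2-yl)pentyl]-3,6-dihydroxy-9-[(4-methoxyphenyl)methoxy]-6-methyl-4-oxonon-7-ynoate
Product: 21 methyl (2S,3R,6S)-3,6-dihydroxy-9-[(4-methoxyphenyl)methoxy]-6-methyl-4-oxo-2-[(3R)-5-oxo-3-(prop-1-en-2-yl)pentyl]non-7-ynoate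
Conditions: PPTS, acetone/H2O (9:1), 40 °C
Reagents that add atoms: water, O
Why: mild acid hydrolysis of the dimethyl acetal is done before silylation, so no silyl ether is at risk, and the PMB ether, tertiary propargylic alcohol and β-hydroxy ketone should tolerate PPTS.

Step 15
Reactants: 21 methyl (2S,3R,6S)-3,6-dihydroxy-9-[(4-methoxyphenyl)methoxy]-6-methyl-4-oxo-2-[(3R)-5-oxo-3-(prop-1-en-2-yl)pentyl]non-7-ynoate
Product: 22 methyl (2S,3R,6S)-9-[(4-methoxyphenyl)methoxy]-6-methyl-4-oxo-2-[(3R)-5-oxo-3-(prop-1-en-2-yl)pentyl]-3,6-bis[(triethylsilyl)oxy]non-7-ynoate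
Conditions: Et3SiOTf, 2,6-lutidine, CH2Cl2, −78 °C
Reagents that add atoms: triethylsilyl trifluoromethanesulfonate, CC[Si](CC)(CC)OS(=O)(=O)C(F)(F)F
Why: O-silylation of the secondary C11 and tertiary C8 hydroxyls by the silyl triflate at −78 °C is much faster than enol silylation of the aldehyde or ketone.

Step 16
Reactants: 22 methyl (2S,3R,6S)-9-[(4-methoxyphenyl)methoxy]-6-methyl-4-oxo-2-[(3R)-5-oxo-3-(prop-1-en-2-yl)pentyl]-3,6-bis[(triethylsilyl)oxy]non-7-ynoate
Product: 23 methyl (2S,3R,6S)-2-[(3R)-7-methoxy-5,7-dioxo-3-(prop-1-en-2-yl)heptyl]-9-[(4-methoxyphenyl)methoxy]-6-methyl-4-oxo-3,6-bis[(triethylsilyl)oxy]non-7-ynoate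
Conditions: N2CHCO2Me, SnCl2 (10 mol %), CH2Cl2, 23 °C
Reagents that add atoms: methyl diazoacetate, COC(=O)C=[N+]=[N-]
Why: Roskamp homologation (addition of the diazo ester to the aldehyde, 1,2-hydride shift, loss of N2) gives the β-keto ester directly and is selective for the aldehyde over the hindered C10 ketone.

Step 17
Reactants: 23 methyl (2S,3R,6S)-2-[(3R)-7-methoxy-5,7-dioxo-3-(prop-1-en-2-yl)heptyl]-9-[(4-methoxyphenyl)methoxy]-6-methyl-4-oxo-3,6-bis[(triethylsilyl)oxy]non-7-ynoate
Product: 24 methyl (2S,3R,6S)-9-hydroxy-2-[(3R)-7-methoxy-5,7-dioxo-3-(prop-1-en-2-yl)heptyl]-6-methyl-4-oxo-3,6-bis[(triethylsilyl)oxy]non-7-ynoate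
Conditions: DDQ, CH2Cl2/pH 7 buffer, 0 °C
Reagents that add atoms: none
Why: oxidative cleavage of the PMB ether (benzylic hydride abstraction, hydrolysis) under buffered conditions should leave the silyl ethers, alkyne, isopropenyl group and β-keto ester intact.

Step 18
Reactants: 24 methyl (2S,3R,6S)-9-hydroxy-2-[(3R)-7-methoxy-5,7-dioxo-3-(prop-1-en-2-yl)heptyl]-6-methyl-4-oxo-3,6-bis[(triethylsilyl)oxy]non-7-ynoate
Product: 25 methyl (2S,3R,6S)-9-[(methanesulfonyl)oxy]-2-[(3R)-7-methoxy-5,7-dioxo-3-(prop-1-en-2-yl)heptyl]-6-methyl-4-oxo-3,6-bis[(triethylsilyl)oxy]non-7-ynoate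
Conditions: MsCl, Et3N, CH2Cl2, −40 °C (used crude)
Reagents that add atoms: methanesulfonyl chloride, CS(=O)(=O)Cl
Why: sulfonylation (via sulfene) of the only free hydroxyl, a primary propargylic one, is far faster at −40 °C than O-sulfonylation of the β-keto ester enol.

Step 19
Reactants: 25 methyl (2S,3R,6S)-9-[(methanesulfonyl)oxy]-2-[(3R)-7-methoxy-5,7-dioxo-3-(prop-1-en-2-yl)heptyl]-6-methyl-4-oxo-3,6-bis[(triethylsilyl)oxy]non-7-ynoate
Product: 28 8,11-bis-O-triethylsilyl ether of the target, via cycloalkyne 26 (not isolated), via alkylidene dihydrofuran 27 (not isolated)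
Conditions: Cs2CO3 (3 equiv), MeCN, 1 mM (25 added by syringe pump), 40 °C; then AuCl(PPh3)/AgOTf (5 mol % each), 23 °C, same flask
Reagents that add atoms: none
Why: Proposed new method: the caesium enolate of the β-keto ester (C3/C4) should displace the primary propargylic mesylate at C5 (SN2 C-alkylation) to close the 14-membered carbocycle as cycloalkyne 26, after which the enolate oxygen adds anti across the gold-activated C6≡C7 bond and protodeauration gives exocyclic enol ether 27, whose 1,3-hydrogen shift under the basic conditions delivers the aromatic furan; the closest known reaction types are the one-pot propargylation/cycloisomerisation of 1,3-dicarbonyl compounds with propargylic electrophiles to 2,3,5-trisubstituted furans and the high-dilution macrocyclic C-alkylation of β-keto ester enolates, merged here into one ring-forming operation. The carbocycle closes in a 14-exo-tet mode and the furan in a 5-exo-dig mode, which creates the 13-membered 2,5-furanophane ring at the same time. No stereocentre is created in 28, because the centre formed at C4 in 26 becomes sp2 and C1, C8, C11 and C12 lie outside the reacting atoms. The step needs C- over O-alkylation and SN2 over SN2′ (soft enolate, unhindered primary C5, C7 shielded by quaternary C8), ring closure over oligomerisation (1 mM, slow addition, caesium counter-ion) and 5-exo over 6-endo attack (again the C8 substituents); the two silyl ethers block retro-aldol cleavage at C8–C9 and hydroxyl participation, and a mesylate instead of a halide keeps the gold catalyst active. Aromatisation of the furan makes the sequence irreversible.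

Step 20
Reactants: 28 8,11-bis-O-triethylsilyl ether of the target
Product: 29 CNP0218204.1
Conditions: HF·pyridine, pyridine, THF, 0 → 23 °C
Reagents that add atoms: none
Why: fluoride-mediated cleavage of both triethylsilyl ethers under buffered, weakly acidic conditions should avoid retro-aldol cleavage of the β-hydroxy ketone and elimination or epimerisation at C11/C12.

**Compound list**
1 | (S)-(+)-carvone, (5S)-2-methyl-5-(prop-1-en-2-yl)cyclohex-2-en-1-one | CC1=CC[C@H](C(C)=C)CC1=O | starting material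
2 | (1S,4S,6S)-1-methyl-4-(prop-1-en-2-yl)-7-oxabicyclo[4.1.0]heptan-2-one (epoxide trans to isopropenyl) | C[C@]12O[C@H]1C[C@H](C(C)=C)CC2=O | intermediate
3 | (3S)-5-oxo-3-(prop-1-en-2-yl)pentanoic acid | C=C(C)[C@@H](CC=O)CC(=O)O | intermediate
4 | methyl (3S)-5,5-dimethoxy-3-(prop-1-en-2-yl)pentanoate | C=C(C)[C@@H](CC(OC)OC)CC(=O)OC | intermediate
5 | (3R)-5,5-dimethoxy-3-(prop-1-en-2-yl)pentan-1-ol | C=C(C)[C@@H](CC(OC)OC)CCO | intermediate
6 | (3S)-5-iodo-1,1-dimethoxy-3-(prop-1-en-2-yl)pentane | C=C(C)[C@@H](CC(OC)OC)CCI | intermediate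
7 | (R)-2-methylglycidol, [(2R)-2-methyloxiran-2-yl]methanol | C[C@@]1(CO)CO1 | starting material
8 | (2S)-2-methyloxirane-2-carbaldehyde | C[C@@]1(C=O)CO1 | intermediate
9 | (2R)-2-ethynyl-2-methyloxirane | C[C@@]1(C#C)CO1 | intermediate
10 | {[(2R)-2-methyloxiran-2-yl]ethynyl}lithium (lithium acetylide) | C[C@@]1(C#C[Li])CO1 | intermediate
11 | 3-[(2R)-2-methyloxiran-2-yl]prop-2-yn-1-ol | C[C@@]1(C#CCO)CO1 | intermediate
12 | (2R)-2-{3-[(4-methoxyphenyl)methoxy]prop-1-yn-1-yl}-2-methyloxirane | C[C@@]1(C#CCOCc2ccc(OC)cc2)CO1 | intermediate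
13 | (2R)-1-iodo-5-[(4-methoxyphenyl)methoxy]-2-methylpent-3-yn-2-ol | C[C@](O)(CI)C#CCOCc1ccc(OC)cc1 | intermediate
14 | dimethyl (2R,3R)-oxirane-2,3-dicarboxylate | COC(=O)[C@@H]1O[C@H]1C(=O)OC | starting material
15 | [(3S)-5,5-dimethoxy-3-(prop-1-en-2-yl)pentyl]magnesium iodide (Grignard reagent) | C=C(C)[C@@H](CC(OC)OC)CC[Mg]I | intermediate
16 | dimethyl (2R,3S)-2-hydroxy-3-[(3R)-5,5-dimethoxy-3-(prop-1-en-2-yl)pentyl]butanedioate | C=C(C)[C@@H](CC(OC)OC)CC[C@H](C(=O)OC)[C@@H](O)C(=O)OC | intermediate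
17 | methyl (2S,3R)-2-[(3R)-5,5-dimethoxy-3-(prop-1-en-2-yl)pentyl]-3-hydroxy-4-[methoxy(methyl)amino]-4-oxobutanoate | C=C(C)[C@@H](CC(OC)OC)CC[C@H](C(=O)OC)[C@@H](O)C(=O)N(C)OC | intermediate
18 | lithium alkoxide of 17 (O-lithiated at C11) | C=C(C)[C@@H](CC(OC)OC)CC[C@H](C(=O)OC)[C@@H](O[Li])C(=O)N(C)OC | intermediate
19 | lithium (2S)-1-lithio-5-[(4-methoxyphenyl)methoxy]-2-methylpent-3-yn-2-olate (dilithio reagent) | C[C@](O[Li])(C[Li])C#CCOCc1ccc(OC)cc1 | intermediate
20 | methyl (2S,3R,6S)-2-[(3R)-5,5-dimethoxy-3-(prop-1-en-2-yl)pentyl]-3,6-dihydroxy-9-[(4-methoxyphenyl)methoxy]-6-methyl-4-oxonon-7-ynoate | C=C(C)[C@@H](CC(OC)OC)CC[C@H](C(=O)OC)[C@@H](O)C(=O)C[C@](C)(O)C#CCOCc1ccc(OC)cc1 | intermediate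
21 | methyl (2S,3R,6S)-3,6-dihydroxy-9-[(4-methoxyphenyl)methoxy]-6-methyl-4-oxo-2-[(3R)-5-oxo-3-(prop-1-en-2-yl)pentyl]non-7-ynoate | C=C(C)[C@@H](CC=O)CC[C@H](C(=O)OC)[C@@H](O)C(=O)C[C@](C)(O)C#CCOCc1ccc(OC)cc1 | intermediate
22 | methyl (2S,3R,6S)-9-[(4-methoxyphenyl)methoxy]-6-methyl-4-oxo-2-[(3R)-5-oxo-3-(prop-1-en-2-yl)pentyl]-3,6-bis[(triethylsilyl)oxy]non-7-ynoate | C=C(C)[C@@H](CC=O)CC[C@H](C(=O)OC)[C@@H](O[Si](CC)(CC)CC)C(=O)C[C@](C)(O[Si](CC)(CC)CC)C#CCOCc1ccc(OC)cc1 | intermediate
23 | methyl (2S,3R,6S)-2-[(3R)-7-methoxy-5,7-dioxo-3-(prop-1-en-2-yl)heptyl]-9-[(4-methoxyphenyl)methoxy]-6-methyl-4-oxo-3,6-bis[(triethylsilyl)oxy]non-7-ynoate | C=C(C)[C@@H](CC(=O)CC(=O)OC)CC[C@H](C(=O)OC)[C@@H](O[Si](CC)(CC)CC)C(=O)C[C@](C)(O[Si](CC)(CC)CC)C#CCOCc1ccc(OC)cc1 | intermediate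
24 | methyl (2S,3R,6S)-9-hydroxy-2-[(3R)-7-methoxy-5,7-dioxo-3-(prop-1-en-2-yl)heptyl]-6-methyl-4-oxo-3,6-bis[(triethylsilyl)oxy]non-7-ynoate | C=C(C)[C@@H](CC(=O)CC(=O)OC)CC[C@H](C(=O)OC)[C@@H](O[Si](CC)(CC)CC)C(=O)C[C@](C)(O[Si](CC)(CC)CC)C#CCO | intermediate
25 | methyl (2S,3R,6S)-9-[(methanesulfonyl)oxy]-2-[(3R)-7-methoxy-5,7-dioxo-3-(prop-1-en-2-yl)heptyl]-6-methyl-4-oxo-3,6-bis[(triethylsilyl)oxy]non-7-ynoate | C=C(C)[C@@H](CC(=O)CC(=O)OC)CC[C@H](C(=O)OC)[C@@H](O[Si](CC)(CC)CC)C(=O)C[C@](C)(O[Si](CC)(CC)CC)C#CCOS(C)(=O)=O | intermediate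
26 | 14-membered cycloalkyne β-keto ester (C6≡C7; ketones at C3 and C10; CO2Me at C4 and C12; triethylsilyl ethers at C8 and C11; 1R,8S,11R,12S; both C4 epimers) | C=C(C)[C@@H]1CC[C@H](C(=O)OC)[C@@H](O[Si](CC)(CC)CC)C(=O)C[C@](C)(O[Si](CC)(CC)CC)C#CCC(C(=O)OC)C(=O)C1 | intermediate
27 | (Z)-alkylidene dihydrofuran (bridged 2,3-dihydrofuran with exocyclic C6=C7 enol ether; 1R,8S,11R,12S) | C=C(C)[C@@H]1CC[C@H](C(=O)OC)[C@@H](O[Si](CC)(CC)CC)C(=O)C[C@](C)(O[Si](CC)(CC)CC)/C=C2/CC(C(=O)OC)=C(C1)O2 | intermediate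
28 | 8,11-bis-O-triethylsilyl ether of the target (1R,8R,11R,12S) | C=C(C)[C@@H]1CC[C@H](C(=O)OC)[C@@H](O[Si](CC)(CC)CC)C(=O)C[C@](C)(O[Si](CC)(CC)CC)CC2=CC(C(=O)OC)=C(C1)O2 | intermediate
29 | CNP0218204.1 (1R,8R,11R,12S) | C=C(C)[C@@H]1CC[C@H](C(=O)OC)[C@@H](O)C(=O)C[C@](C)(O)CC2=CC(C(=O)OC)=C(C1)O2 | target

**Step count and risks**
Total step count: 20. Longest linear sequence: 15 steps (steps 1–5 and 11–20, from (S)-carvone).

Step 19 is the most likely to fail. Intermolecular alkylation may outrun ring closure (oligomers), the C8 silyloxy group may be lost by β-elimination from the vinyl-gold or vinyl-anion stage (giving a 2-alkenylfuran), carbonate may deactivate the gold catalyst, and prolonged base may epimerise C11. The fallback sets out from 25, gives up the cascade and makes the two bonds in two separate reactions of known type. Macrocyclic C-alkylation alone (Cs2CO3, MeCN, 1 mM, 23 °C), followed by work-up and chromatography, gives cycloalkyne 26 as an isolated compound (already in the list, so no new compound arises, F0). This 2-propargyl β-keto ester is then cycloisomerised in a second flask, free of base and halide, with NaAuCl4·2H2O (5 mol %) in MeCN at 23 °C, and a short treatment with Et3N completes the hydrogen shift. The fallback comes back to the route at 28.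

Step 13 is the second risk. The β-oxido alkyllithium 19 may eliminate lithium oxide before it is acylated, and the organolithium may attack the C20 methyl ester or deprotonate C12 (epimerisation). The fallback uses a sulfone-stabilised carbanion and sets out from epoxide 12. PhSO2Na in DMF/H2O at 80 °C opens the epoxide at CH2 to give (2R)-5-[(4-methoxyphenyl)methoxy]-2-methyl-1-(phenylsulfonyl)pent-3-yn-2-ol F1. Its dianion (n-BuLi, 2.1 equiv, THF, −78 °C) is acylated by the lithium alkoxide 18 of Weinreb amide 17 to give β-keto sulfone F2. Reductive desulfonylation with aluminium amalgam (Al, HgCl2, THF/H2O, 0 °C) then comes back to the route at 20.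

Step 12 is the third risk. Site selectivity between the two methyl esters may be poor, with amidation at C20 or at both esters. The fallback sets out from 16 and differentiates the carboxyl groups through a ring. LiOH in THF/H2O gives (2R,3S)-2-hydroxy-3-[(3R)-5,5-dimethoxy-3-(prop-1-en-2-yl)pentyl]butanedioic acid F3. 2,2-Dimethoxypropane with PPTS ties only the α-hydroxy acid into dioxolanone acid F4. Me3SiCHN2 in MeOH/toluene gives dioxolanone methyl ester F5. MeNH(OMe)·HCl with iPrMgCl in THF at −20 °C opens the activated dioxolanone, and the fallback comes back to the route at 17.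

Further compounds
F0 | step 19 | none | none
F1 | step 13 | (2R)-5-[(4-methoxyphenyl)methoxy]-2-methyl-1-(phenylsulfonyl)pent-3-yn-2-ol | C[C@](O)(CS(=O)(=O)c1ccccc1)C#CCOCc1ccc(OC)cc1
F2 | step 13 | β-keto sulfone (20 with a phenylsulfonyl group at C9, both C9 epimers) | C=C(C)[C@@H](CC(OC)OC)CC[C@H](C(=O)OC)[C@@H](O)C(=O)C(S(=O)(=O)c1ccccc1)[C@](C)(O)C#CCOCc1ccc(OC)cc1
F3 | step 12 | (2R,3S)-2-hydroxy-3-[(3R)-5,5-dimethoxy-3-(prop-1-en-2-yl)pentyl]butanedioic acid | C=C(C)[C@@H](CC(OC)OC)CC[C@H](C(=O)O)[C@@H](O)C(=O)O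
F4 | step 12 | dioxolanone acid: (2S)-2-[(4R)-2,2-dimethyl-5-oxo-1,3-dioxolan-4-yl]-2-[(3R)-5,5-dimethoxy-3-(prop-1-en-2-yl)pentyl]acetic acid | C=C(C)[C@@H](CC(OC)OC)CC[C@H](C(=O)O)[C@H]1OC(C)(C)OC1=O
F5 | step 12 | dioxolanone methyl ester (methyl ester of F4) | C=C(C)[C@@H](CC(OC)OC)CC[C@H](C(=O)OC)[C@H]1OC(C)(C)OC1=O
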